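The benzene ring of coumarin B is built onto ring A instead of being joined to it by cross-coupling. C8 of coumarin B carries C6 of coumarin A and is flanked by C7–O and C8a–O. This is a 2-arylresorcinol array, the substitution pattern a vinylketene/siloxyalkyne benzannulation produces. Heating cyclobutenone with the triisopropylsilyl ynol ether of 2,4-bis(benzyloxy)phenylacetylene makes C8–C8a, C6–C7 and C4a–C8a in one operation. The congested C6(A)–C8(B) bond is already present as the aryl–C(sp) bond. O1 and O7 of coumarin B come out distinguishable, one as a free phenol and the other as a silyl ether. Two formylations, one selective O-alkylation, a double lactonisation and a Perkin closure of coumarin C complete the route.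

Key step: step 6

Assumption: the SMILES defines no configuration for the C6(A)–C8(B) axis and the target has no stereocentre, so no axial control is attempted and any slowly rotating intermediate is taken as racemic.

Step 1
Reactants: 1 2,4-dihydroxybenzaldehyde
Product: 2 2,4-bis(benzyloxy)benzaldehyde
Conditions: BnBr (2.4 equiv), K2CO3 (3 equiv), DMF, 60 °C
Reagents that add atoms: benzyl bromide BrCc1ccccc1
Why: Double Williamson etherification in warm DMF also alkylates the hydrogen-bonded 2-OH, and two identical benzyl groups can later be removed together at low temperature without touching a silyl ether.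

Step 2
Reactants: 2 2,4-bis(benzyloxy)benzaldehyde
Product: 3 2,4-bis(benzyloxy)-1-ethynylbenzene
Conditions: dimethyl (1-diazo-2-oxopropyl)phosphonate (1.3 equiv), K2CO3 (2 equiv), MeOH/THF, rt
Reagents that add atoms: dimethyl (1-diazo-2-oxopropyl)phosphonate COP(=O)(OC)C(=[N+]=[N-])C(C)=O
Why: The Ohira–Bestmann variant of the Seyferth–Gilbert homologation turns a non-enolisable, electron-rich aryl aldehyde into the terminal alkyne under carbonate conditions that leave benzyl ethers alone.

Step 3
Reactants: 3 2,4-bis(benzyloxy)-1-ethynylbenzene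
Product: 6 {[2,4-bis(benzyloxy)phenyl]ethynyloxy}triisopropylsilane, via lithium acetylide 4 (not isolated), via lithium ynolate 5 (not isolated)
Conditions: LiN(SiMe3)2, THF, −78 °C; t-BuOOLi (from anhydrous t-BuOOH and LiN(SiMe3)2), −78 → 0 °C; TIPSOTf, −78 → 0 °C; filtration through Et3N-deactivated silica
Reagents that add atoms: tert-butyl hydroperoxide CC(C)(C)OO; triisopropylsilyl trifluoromethanesulfonate CC(C)[Si](OS(=O)(=O)C(F)(F)F)(C(C)C)C(C)C
Why: Oxidation of a lithium acetylide by attack on the O–O bond of lithium tert-butyl peroxide gives the ynolate, the bulky hard silyl triflate traps it on oxygen, and only an amide base at low temperature is used, so the benzylic positions are not metalated.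

Step 4
Reactants: 7 3-oxocyclobutanecarboxylic acid
Product: 8 3-bromocyclobutanone
Conditions: HgO, Br2, MgSO4, CH2Cl2, reflux
Reagents that add atoms: bromine BrBr
Why: The Cristol–Firth form of the Hunsdiecker bromodecarboxylation is the established entry to this bromoketone through the acyl hypobromite and a cyclobutyl radical.

Step 5
Reactants: 8 3-bromocyclobutanone
Product: 9 cyclobutenone
Conditions: n-Bu3N (2 equiv), neat, rt, vacuum transfer into a −78 °C trap, then kept cold as a toluene solution
Reagents that add atoms: none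
Why: E1cB dehydrobromination of a β-bromoketone by a non-nucleophilic, non-volatile amine lets the volatile enone distil away from the base as it forms, which limits polymerisation.

Step 6
Reactants: 6 {[2,4-bis(benzyloxy)phenyl]ethynyloxy}triisopropylsilane; 9 cyclobutenone
Product: 14 2-[2,4-bis(benzyloxy)phenyl]-3-(triisopropylsilyloxy)phenol, via vinylketene 10 (not isolated), via vinylcyclobutenone adduct 11 (not isolated), via dienylketene 12 (not isolated), via cyclohexadienone tautomer 13 (not isolated)
Conditions: 6 in toluene, BHT (cat.), 80 °C, slow addition of 9 (2 equiv, toluene solution), then 110 °C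
Reagents that add atoms: none
Why: This is a Danheiser benzannulation, the closest known reaction type being cyclobutenones with triisopropylsiloxyalkynes to give resorcinol monosilyl ethers: 9 opens thermally (4π, conrotatory) to vinylketene 10, and the aryl-bearing alkyne carbon of 6 attacks the ketene carbonyl carbon in a [2+2] cycloaddition that forms C8–C8a and C6–C7 and gives 11. A second, reversible 4π opening of 11 gives dienylketene 12, and the isomer that holds the vinyl group cis to the ketene closes irreversibly. The one ring that remains, the benzene ring of coumarin B, is closed by this thermal disrotatory 6π electrocyclisation (C4a–C8a), after which 13 tautomerises to phenol 14. No stereocentre is created in 14, because the sp3 carbon of racemic 11 ends as an arene CH. The selectivity needed is the orientation of the [2+2]: the silyloxy oxygen sits directly on the triple bond, makes the aryl-bearing carbon the nucleophilic one and outweighs the opposing push of the dialkoxyaryl group, so the aryl group ends between the two oxygens. Slow addition of 9 keeps 10 dilute, so that capture by the electron-rich alkyne should outrun polymerisation and acylation of the hindered product phenol.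

Step 7
Reactants: 14 2-[2,4-bis(benzyloxy)phenyl]-3-(triisopropylsilyloxy)phenol
Product: 15 3-[2,4-bis(benzyloxy)phenyl]-2-hydroxy-4-(triisopropylsilyloxy)benzaldehyde
Conditions: MgCl2 (3 equiv), Et3N (4 equiv), (CH2O)n (6 equiv), MeCN, reflux; 1 M HCl work-up
Reagents that add atoms: paraformaldehyde (as formaldehyde) C=O
Why: In the Casnati–Skattebøl ortho-formylation the magnesium phenoxide delivers formaldehyde to the only free ortho position (future C4a of coumarin B), a second formaldehyde takes up hydride, and ring A stays untouched because it has no free OH.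

Step 8
Reactants: 15 3-[2,4-bis(benzyloxy)phenyl]-2-hydroxy-4-(triisopropylsilyloxy)benzaldehyde
Product: 17 2,4-bis(benzyloxy)-5-[3-formyl-2-hydroxy-6-(triisopropylsilyloxy)phenyl]benzaldehyde, via aryl iminium chloride 16 (not isolated)
Conditions: POCl3 (3 equiv, premixed with DMF at 0 °C), DMF, 0 → 60 °C; then ice–water, rt
Reagents that add atoms: N,N-dimethylformamide CN(C)C=O; water O
Why: In the Vilsmeier–Haack formylation the weak chloroiminium electrophile prefers the resorcinol diether ring A over the formyl-deactivated ring B and enters para to the 2-benzyloxy and ortho to the 4-benzyloxy group (future C4a of coumarin A), since the site between the two ethers is sterically closed.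

Step 9
Reactants: 17 2,4-bis(benzyloxy)-5-[3-formyl-2-hydroxy-6-(triisopropylsilyloxy)phenyl]benzaldehyde
Product: 18 5-[3-formyl-2-hydroxy-6-(triisopropylsilyloxy)phenyl]-2,4-dihydroxybenzaldehyde
Conditions: BCl3 (5 equiv), pentamethylbenzene (6 equiv), CH2Cl2, −78 °C; then H2O
Reagents that add atoms: none
Why: Lewis-acid debenzylation of aryl benzyl ethers with pentamethylbenzene as a non-basic benzyl cation trap runs at −78 °C, where aldehydes and the hindered aryl silyl ether should persist and no C-benzylation of the electron-rich rings is expected.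

Step 10
Reactants: 18 5-[3-formyl-2-hydroxy-6-(triisopropylsilyloxy)phenyl]-2,4-dihydroxybenzaldehyde; 19 tert-butyl bromoacetate
Product: 20 tert-butyl 2-{4-formyl-2-[3-formyl-2-hydroxy-6-(triisopropylsilyloxy)phenyl]-5-hydroxyphenoxy}acetate
Conditions: 19 (1.05 equiv), K2CO3 (1.1 equiv), acetone, 0 °C → rt
Reagents that add atoms: none
Why: This chemoselective Williamson etherification follows the known 4-O-selectivity of 2,4-dihydroxybenzaldehydes, because only the ring A hydroxyl para to the formyl group is unchelated and most acidic, while one equivalent of mild base and a very reactive bromide keep the phenoxide short-lived so that silyl transfer across the biaryl should not compete.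

Step 11
Reactants: 20 tert-butyl 2-{4-formyl-2-[3-formyl-2-hydroxy-6-(triisopropylsilyloxy)phenyl]-5-hydroxyphenoxy}acetate
Product: 22 tert-butyl 2-({2-oxo-6-[2-oxo-7-(triisopropylsilyloxy)-2H-chromen-8-yl]-2H-chromen-7-yl}oxy)acetate, via bis(phosphoranylideneacetate) ester 21 (not isolated)
Conditions: Ph3P=C=C=O (2.4 equiv), toluene, reflux
Reagents that add atoms: ketenylidenetriphenylphosphorane O=C=C=P(c1ccccc1)(c1ccccc1)c1ccccc1
Why: In this domino addition–intramolecular Wittig olefination each salicylaldehyde OH adds to the cumulated ylide, and the resulting aryl ester ylide can only close on its neighbouring formyl group to the cis-configured six-membered lactone, at a temperature that spares the tert-butyl ester and the silyl ether.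

Step 12
Reactants: 22 tert-butyl 2-({2-oxo-6-[2-oxo-7-(triisopropylsilyloxy)-2H-chromen-8-yl]-2H-chromen-7-yl}oxy)acetate
Product: 23 2-({2-oxo-6-[2-oxo-7-(triisopropylsilyloxy)-2H-chromen-8-yl]-2H-chromen-7-yl}oxy)acetic acid
Conditions: TFA/CH2Cl2 (1:2), 0 °C → rt
Reagents that add atoms: none
Why: Acidolysis of the tert-butyl ester by loss of isobutene needs no base, so the two lactones stay closed and the acid-robust aryl triisopropylsilyl ether stays in place.

Step 13
Reactants: 23 2-({2-oxo-6-[2-oxo-7-(triisopropylsilyloxy)-2H-chromen-8-yl]-2H-chromen-7-yl}oxy)acetic acid; 1 2,4-dihydroxybenzaldehyde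
Product: 24 3-({2-oxo-6-[2-oxo-7-(triisopropylsilyloxy)-2H-chromen-8-yl]-2H-chromen-7-yl}oxy)-2-oxo-2H-chromen-7-yl acetate
Conditions: 1 (1.5 equiv), Ac2O, Et3N (3 equiv), 120 °C
Reagents that add atoms: acetic anhydride CC(=O)OC(C)=O
Why: In the Perkin–Oglialoro condensation the mixed anhydride of the aryloxyacetic acid acylates the 2-OH of 1, its aryloxy-activated CH2 condenses with the formyl group and dehydration closes coumarin C with the ether oxygen on C3, which is the classical route to 3-aryloxy-7-acetoxycoumarins.

Step 14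
Reactants: 24 3-({2-oxo-6-[2-oxo-7-(triisopropylsilyloxy)-2H-chromen-8-yl]-2H-chromen-7-yl}oxy)-2-oxo-2H-chromen-7-yl acetate
Product: 26 7-hydroxy-8-{7-[(7-hydroxy-2-oxo-2H-chromen-3-yl)oxy]-2-oxo-2H-chromen-6-yl}-2H-chromen-2-one (CNP0215289.0), via desilylated acetate 25 (not isolated)
Conditions: n-Bu4NF (1.2 equiv), THF, 0 °C; then K2CO3 (3 equiv), MeOH, rt; then 1 M HCl
Reagents that add atoms: none
Why: Fluoride-induced Si–O cleavage followed in the same flask by carbonate-mediated methanolysis of the aryl acetate frees both phenols, the final acidification re-closes any lactone opened reversibly, and partial silyl-to-acetyl exchange in step 13 would be cleared by the same treatment.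

Compound list
1 | 2,4-dihydroxybenzaldehyde | O=Cc1ccc(O)cc1O | starting material
2 | 2,4-bis(benzyloxy)benzaldehyde | O=Cc1ccc(OCc2ccccc2)cc1OCc1ccccc1 | intermediate
3 | 2,4-bis(benzyloxy)-1-ethynylbenzene | C#Cc1ccc(OCc2ccccc2)cc1OCc1ccccc1 | intermediate
4 | lithium [2,4-bis(benzyloxy)phenyl]acetylide | [Li+].[C-]#Cc1ccc(OCc2ccccc2)cc1OCc1ccccc1 | intermediate
5 | lithium 2-[2,4-bis(benzyloxy)phenyl]ethynolate | [Li+].[O-]C#Cc1ccc(OCc2ccccc2)cc1OCc1ccccc1 | intermediate
6 | {[2,4-bis(benzyloxy)phenyl]ethynyloxy}triisopropylsilane | CC(C)[Si](OC#Cc1ccc(OCc2ccccc2)cc1OCc1ccccc1)(C(C)C)C(C)C | intermediate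
7 | 3-oxocyclobutanecarboxylic acid | O=C1CC(C(=O)O)C1 | starting material
8 | 3-bromocyclobutanone | O=C1CC(Br)C1 | intermediate
9 | cyclobutenone (cyclobut-2-en-1-one) | O=C1CC=C1 | intermediate
10 | vinylketene (buta-1,3-dien-1-one) | C=CC=C=O | intermediate
11 | 2-[2,4-bis(benzyloxy)phenyl]-3-(triisopropylsilyloxy)-4-vinylcyclobut-2-en-1-one (racemic) | O=C1C(c2ccc(OCc3ccccc3)cc2OCc2ccccc2)=C(O[Si](C(C)C)(C(C)C)C(C)C)C1C=C | intermediate
12 | (3E)-2-[2,4-bis(benzyloxy)phenyl]-3-(triisopropylsilyloxy)hexa-1,3,5-trien-1-one (vinyl cis to the ketene) | O=C=C(c1ccc(OCc2ccccc2)cc1OCc1ccccc1)/C(O[Si](C(C)C)(C(C)C)C(C)C)=C\C=C | intermediate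
13 | 2-[2,4-bis(benzyloxy)phenyl]-3-(triisopropylsilyloxy)cyclohexa-2,4-dien-1-one | O=C1CC=CC(O[Si](C(C)C)(C(C)C)C(C)C)=C1c1ccc(OCc2ccccc2)cc1OCc1ccccc1 | intermediate
14 | 2-[2,4-bis(benzyloxy)phenyl]-3-(triisopropylsilyloxy)phenol | Oc1cccc(O[Si](C(C)C)(C(C)C)C(C)C)c1-c1ccc(OCc2ccccc2)cc1OCc1ccccc1 | intermediate
15 | 3-[2,4-bis(benzyloxy)phenyl]-2-hydroxy-4-(triisopropylsilyloxy)benzaldehyde | O=Cc1ccc(O[Si](C(C)C)(C(C)C)C(C)C)c(-c2ccc(OCc3ccccc3)cc2OCc2ccccc2)c1O | intermediate
16 | N-{2,4-bis(benzyloxy)-5-[3-formyl-2-hydroxy-6-(triisopropylsilyloxy)phenyl]benzylidene}-N-methylmethanaminium chloride | C[N+](C)=Cc1cc(-c2c(O)c(C=O)ccc2O[Si](C(C)C)(C(C)C)C(C)C)c(OCc2ccccc2)cc1OCc1ccccc1.[Cl-] | intermediate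
17 | 2,4-bis(benzyloxy)-5-[3-formyl-2-hydroxy-6-(triisopropylsilyloxy)phenyl]benzaldehyde | O=Cc1cc(-c2c(O)c(C=O)ccc2O[Si](C(C)C)(C(C)C)C(C)C)c(OCc2ccccc2)cc1OCc1ccccc1 | intermediate
18 | 5-[3-formyl-2-hydroxy-6-(triisopropylsilyloxy)phenyl]-2,4-dihydroxybenzaldehyde | O=Cc1cc(-c2c(O)c(C=O)ccc2O[Si](C(C)C)(C(C)C)C(C)C)c(O)cc1O | intermediate
19 | tert-butyl bromoacetate | CC(C)(C)OC(=O)CBr | starting material
20 | tert-butyl 2-{4-formyl-2-[3-formyl-2-hydroxy-6-(triisopropylsilyloxy)phenyl]-5-hydroxyphenoxy}acetate | CC(C)(C)OC(=O)COc1cc(O)c(C=O)cc1-c1c(O)c(C=O)ccc1O[Si](C(C)C)(C(C)C)C(C)C | intermediate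
21 | bis[(triphenylphosphoranylidene)acetate] ester of 20 at both phenolic oxygens | CC(C)(C)OC(=O)COc1cc(OC(=O)C=P(c2ccccc2)(c2ccccc2)c2ccccc2)c(C=O)cc1-c1c(OC(=O)C=P(c2ccccc2)(c2ccccc2)c2ccccc2)c(C=O)ccc1O[Si](C(C)C)(C(C)C)C(C)C | intermediate
22 | tert-butyl 2-({2-oxo-6-[2-oxo-7-(triisopropylsilyloxy)-2H-chromen-8-yl]-2H-chromen-7-yl}oxy)acetate | CC(C)(C)OC(=O)COc1cc2oc(=O)ccc2cc1-c1c(O[Si](C(C)C)(C(C)C)C(C)C)ccc2ccc(=O)oc12 | intermediate
23 | 2-({2-oxo-6-[2-oxo-7-(triisopropylsilyloxy)-2H-chromen-8-yl]-2H-chromen-7-yl}oxy)acetic acid | O=C(O)COc1cc2oc(=O)ccc2cc1-c1c(O[Si](C(C)C)(C(C)C)C(C)C)ccc2ccc(=O)oc12 | intermediate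
24 | 3-({2-oxo-6-[2-oxo-7-(triisopropylsilyloxy)-2H-chromen-8-yl]-2H-chromen-7-yl}oxy)-2-oxo-2H-chromen-7-yl acetate | CC(=O)Oc1ccc2cc(Oc3cc4oc(=O)ccc4cc3-c3c(O[Si](C(C)C)(C(C)C)C(C)C)ccc4ccc(=O)oc34)c(=O)oc2c1 | intermediate
25 | 3-{[6-(7-hydroxy-2-oxo-2H-chromen-8-yl)-2-oxo-2H-chromen-7-yl]oxy}-2-oxo-2H-chromen-7-yl acetate | CC(=O)Oc1ccc2cc(Oc3cc4oc(=O)ccc4cc3-c3c(O)ccc4ccc(=O)oc34)c(=O)oc2c1 | intermediate
26 | 7-hydroxy-8-{7-[(7-hydroxy-2-oxo-2H-chromen-3-yl)oxy]-2-oxo-2H-chromen-6-yl}-2H-chromen-2-one (CNP0215289.0) | O=c1ccc2cc(-c3c(O)ccc4ccc(=O)oc34)c(Oc3cc4ccc(O)cc4oc3=O)cc2o1 | target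

Total step count: 14. Longest linear sequence: 12 steps (steps 1–3 and 6–14). Steps 4 and 5 form the two-step cyclobutenone branch.

Steps most likely to fail

Step 6. Several things may go wrong. Cyclobutenone may polymerise, or the vinylketene may react with itself before the alkyne captures it. Surplus ketene may acylate the product phenol. The ynol ether may decay thermally or protically. The donor aryl group may weaken the polarisation that fixes the orientation of the [2+2]. The fallback sets out from 6 and comes back to the route at 14 through 10 and 11. It makes the vinylketene at room temperature by a photochemical Wolff rearrangement instead of a thermal ring opening. 3-Chloropropanoyl chloride is treated with Me3SiCHN2 in MeCN/THF at 0 °C to give 4-chloro-1-diazobutan-2-one F1. Et3N in CH2Cl2 eliminates HCl to give 1-diazobut-3-en-2-one F2. Irradiation of F2 with 6 at 254 nm in CH2Cl2 releases 10, which is trapped as 11. Brief heating in toluene then completes the opening, closure and tautomerisation to 14.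

Step 13. Acetic anhydride itself may undergo Perkin condensation with the aldehyde, the hindered mixed anhydride may enolise slowly, and the advanced acid may decompose thermally at 120 °C. The fallback sets out from 23 and 1 and comes back at 26. It separates acylation from ring closure and avoids hot anhydride. Selective silylation of the unchelated hydroxyl of 1 (TIPSCl, imidazole, CH2Cl2, 0 °C) gives 2-hydroxy-4-(triisopropylsilyloxy)benzaldehyde F3. Carbodiimide coupling with 23 (EDC·HCl, DMAP, CH2Cl2, rt) gives the 2-formyl-5-(triisopropylsilyloxy)phenyl ester F4. An intramolecular Knoevenagel-type aldol condensation (i-Pr2NEt, MeCN, 60 °C) gives the bis(triisopropylsilyl) tricoumarin F5. Double desilylation with n-Bu4NF/AcOH in THF then gives 26 directly.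

Step 10. The chelated phenols may be over-alkylated, and base may induce silyl migration from O7 of ring B to the neighbouring ring A phenoxide or remove the silyl group altogether. The fallback sets out from 18 and comes back at 20. It replaces phenoxide alkylation by a Mitsunobu etherification with tert-butyl glycolate (PPh3, DIAD, THF, 0 °C). This activates the alcohol instead of the phenol, needs no added base and is known to pick the unchelated 4-OH of 2,4-dihydroxybenzaldehydes. It makes no compound outside the list (F0).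

Further compounds
F1 | step 6 | 4-chloro-1-diazobutan-2-one | ClCCC(=O)C=[N+]=[N-]
F2 | step 6 | 1-diazobut-3-en-2-one | C=CC(=O)C=[N+]=[N-]
F3 | step 13 | 2-hydroxy-4-(triisopropylsilyloxy)benzaldehyde | O=Cc1ccc(O[Si](C(C)C)(C(C)C)C(C)C)cc1O
F4 | step 13 | 2-formyl-5-(triisopropylsilyloxy)phenyl 2-({2-oxo-6-[2-oxo-7-(triisopropylsilyloxy)-2H-chromen-8-yl]-2H-chromen-7-yl}oxy)acetate | O=Cc1ccc(O[Si](C(C)C)(C(C)C)C(C)C)cc1OC(=O)COc1cc2oc(=O)ccc2cc1-c1c(O[Si](C(C)C)(C(C)C)C(C)C)ccc2ccc(=O)oc12
F5 | step 13 | 7-(triisopropylsilyloxy)-8-(2-oxo-7-{[2-oxo-7-(triisopropylsilyloxy)-2H-chromen-3-yl]oxy}-2H-chromen-6-yl)-2H-chromen-2-one | CC(C)[Si](Oc1ccc2cc(Oc3cc4oc(=O)ccc4cc3-c3c(O[Si](C(C)C)(C(C)C)C(C)C)ccc4ccc(=O)oc34)c(=O)oc2c1)(C(C)C)C(C)C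
F0 | step 10 | none | none
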